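**Retrosynthetic overview**
- The ester C–O bond is made last: 2-phenylethyl octacosanoate ⇒ octacosanoyl chloride + 2-phenylethanol.
- Octacosanoic acid ⇒ 7-oxooctacosanoic acid (C=O to CH2, Wolff–Kishner) ⇒ 2-docosanoylcyclohexanone (retro-Claisen ring opening read backwards).
- The key C–C disconnection is C6–C7 of the C28 chain: crossed Claisen-type acylation of cyclohexanone (C6, as its morpholine enamine) by docosanoyl chloride (C22).
- No ring is formed. The phenyl ring is bought in 2-phenylethanol, and the bought six-membered cyclohexanone ring is opened after the key step.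

Assumption: the target has no stereocentre and no stereogenic double bond, so the SMILES describes one achiral compound and no step needs stereocontrol.

**Step 1**
Reactants: 1 docosanoic acid (behenic acid, at least 99% homologue purity)
Product: 2 docosanoyl chloride
Conditions: SOCl2 (1.5 equiv), DMF (cat.), toluene, 70 °C, 3 h; evaporate, strip with toluene
Reagents that add atoms: thionyl chloride, O=S(Cl)Cl
Why: Acid chloride formation by nucleophilic acyl substitution through the chlorosulfite is irreversible because the co-products are gases, and the saturated chain has no other reactive site.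

**Step 2**
Reactants: 3 cyclohexanone; 4 morpholine
Product: 5 N-(cyclohex-1-en-1-yl)morpholine
Conditions: 4 (1.2 equiv), TsOH·H2O (0.5 mol %), toluene, reflux, Dean–Stark, 5 h; distil under vacuum
Reagents that add atoms: none
Why: Acid-catalysed enamine condensation (Stork enamine formation) is driven to completion by azeotropic removal of water and creates no stereocentre.

**Step 3**
Reactants: 2 docosanoyl chloride; 5 N-(cyclohex-1-en-1-yl)morpholine
Product: 7 rac-2-docosanoylcyclohexan-1-one, via acyl enamine 6 (not isolated)
Conditions: 5 (1.2 equiv), Et3N (1.2 equiv), CHCl3, 35 °C, slow addition of 2, 4 h; then 20% aq HCl, reflux, 5 h; recrystallise from MeOH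
Reagents that add atoms: water, O
Why: In this intermolecular crossed Claisen-type condensation, run as the Stork enamine acylation, the nucleophilic enamine carbon attacks the acyl chloride, the vinylogous amide 6 is too deactivated to react twice, and acid hydrolysis frees the 1,3-diketone, whose new C2 centre is enolisable, forms racemic and is erased in step 4.

**Step 4**
Reactants: 7 rac-2-docosanoylcyclohexan-1-one
Product: 8 7-oxooctacosanoic acid
Conditions: NaOH (3 equiv), EtOH–H2O, reflux, 2 h; then 2 M HCl to pH 1; recrystallise from EtOH
Reagents that add atoms: sodium hydroxide, [Na+].[OH-]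
Why: In this retro-Claisen cleavage of a 1,3-diketone, hydroxide adds to the more accessible ring carbonyl and expels the enolate of the long-chain ketone, the carboxylate formed makes the ring opening irreversible, and the labile centre becomes a CH2.

**Step 5**
Reactants: 8 7-oxooctacosanoic acid; 9 hydrazine monohydrate
Product: 11 octacosanoic acid, via hydrazone 10 (not isolated)
Conditions: 9 (4 equiv), KOH (4 equiv), diethylene glycol, 130 °C, 2 h; distil to 200 °C, 5 h; then 2 M HCl; recrystallise from toluene
Reagents that add atoms: none
Why: The Wolff–Kishner reduction in the Huang-Minlon form turns the isolated dialkyl ketone into CH2 by base-induced loss of nitrogen from the hydrazone, while the carboxylate is inert and the 7-oxo group is too remote to cyclise onto it.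

**Step 6**
Reactants: 11 octacosanoic acid
Product: 12 octacosanoyl chloride
Conditions: SOCl2 (2 equiv), DMF (cat.), toluene, 75 °C, 3 h; evaporate, strip with toluene
Reagents that add atoms: thionyl chloride, O=S(Cl)Cl
Why: This is the same acid chloride formation as in step 1, and warm toluene overcomes the low solubility of the C28 acid so that activation is complete.

**Step 7**
Reactants: 12 octacosanoyl chloride; 13 2-phenylethanol
Product: 14 2-phenylethyl octacosanoate
Conditions: 13 (1.1 equiv), pyridine (1.5 equiv), DMAP (5 mol %), toluene, 0 to 45 °C, 4 h; wash with dilute HCl and aq NaHCO3; recrystallise from acetone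
Reagents that add atoms: none
Why: DMAP-catalysed acylation of an unhindered primary alcohol by an acid chloride (nucleophilic acyl substitution) is fast and irreversible and sets no stereocentre.

**Compound list**
1 | docosanoic acid | CCCCCCCCCCCCCCCCCCCCCC(=O)O | starting material
2 | docosanoyl chloride | CCCCCCCCCCCCCCCCCCCCCC(=O)Cl | intermediate
3 | cyclohexanone | O=C1CCCCC1 | starting material
4 | morpholine | C1COCCN1 | starting material
5 | N-(cyclohex-1-en-1-yl)morpholine | C1CCC(=CC1)N1CCOCC1 | intermediate
6 | 1-[2-(morpholin-4-yl)cyclohex-1-en-1-yl]docosan-1-one (acyl enamine) | CCCCCCCCCCCCCCCCCCCCCC(=O)C1=C(CCCC1)N1CCOCC1 | intermediate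
7 | rac-2-docosanoylcyclohexan-1-one (keto–enol mixture, labile centre) | CCCCCCCCCCCCCCCCCCCCCC(=O)C1CCCCC1=O | intermediate
8 | 7-oxooctacosanoic acid | CCCCCCCCCCCCCCCCCCCCCC(=O)CCCCCC(=O)O | intermediate
9 | hydrazine monohydrate | NN.O | starting material
10 | 7-hydrazinylideneoctacosanoic acid (hydrazone, E/Z mixture) | CCCCCCCCCCCCCCCCCCCCCC(=NN)CCCCCC(=O)O | intermediate
11 | octacosanoic acid | CCCCCCCCCCCCCCCCCCCCCCCCCCCC(=O)O | intermediate
12 | octacosanoyl chloride | CCCCCCCCCCCCCCCCCCCCCCCCCCCC(=O)Cl | intermediate
13 | 2-phenylethanol | OCCc1ccccc1 | starting material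
14 | 2-phenylethyl octacosanoate | CCCCCCCCCCCCCCCCCCCCCCCCCCCC(=O)OCCc1ccccc1 | target

Total step count: 7. Longest linear sequence: 6 (steps 1, 3, 4, 5, 6, 7). Step 2 is the side branch.

**Three steps most likely to fail**

**Step 3, the key acylation.**
- Risk: Et3N can dehydrochlorinate 2 to the alkylketene, which dimerises. Any free morpholine is N-acylated. Either path lowers the yield of C-acylation.
- The fallback sets out from 2 and 3 and comes back at 7.
- It drops the enamine and makes the same bond by Claisen-type acylation of a preformed lithium enolate, using an acyl azolide that cannot form a ketene.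
- Compound 2 is stirred with 1H-benzotriazole and Et3N in CH2Cl2 at 20 °C to give 1-(benzotriazol-1-yl)docosan-1-one F1.
- Compound 3 (2.2 equiv, the second equivalent deprotonates the diketone as it forms) is converted by LiN(i-Pr)2 in THF at −78 °C into lithium cyclohex-1-en-1-olate F2.
- F1 in warm THF is added, the mixture is allowed to reach 20 °C, and it is quenched with aqueous NH4Cl to give 7.

**Step 4, the ring opening.**
- Risk: hydroxide may attack the exocyclic carbonyl instead. That only deacylates 7 to docosanoate and cyclohexanone, and the C22 acid is hard to remove from C28 material.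
- The fallback sets out from 2 and comes back at 11.
- It uses a cyclic 1,3-dione in which both carbonyl groups lie in the ring, so that either attack gives the same keto acid.
- Rosenmund reduction of 2 (H2, Pd on BaSO4, 2,6-lutidine, THF, 25 °C) gives docosanal F3.
- F3, cyclohexane-1,3-dione, diethyl 2,6-dimethyl-1,4-dihydropyridine-3,5-dicarboxylate (Hantzsch ester) and L-proline (20 mol %) are combined in CH2Cl2 at 25 °C. They undergo Knoevenagel (aldol-type) condensation to 2-docosylidenecyclohexane-1,3-dione F4.
- F4 is reduced in the same flask by hydride transfer to 2-docosylcyclohexane-1,3-dione F5.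
- Refluxing aqueous NaOH opens F5 by retro-Claisen cleavage to 5-oxooctacosanoic acid F6.
- The conditions of step 5 take F6 through 5-hydrazinylideneoctacosanoic acid F7 to 11.

**Step 5, the deoxygenation.**
- Risk: the potassium soap of a C28 acid foams and dissolves poorly in the glycol. Hydrazone breakdown may then stall, or azine may form, leaving oxygenated material that co-crystallises with 11.
- The fallback sets out from 8 and comes back at 11.
- It replaces the hot basic hydrazone chemistry by a Mozingo reduction under near-neutral conditions.
- Compound 8 with ethane-1,2-dithiol and BF3·OEt2 in CH2Cl2 at 25 °C gives 6-(2-henicosyl-1,3-dithiolan-2-yl)hexanoic acid F8.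
- Raney Ni in refluxing EtOH desulfurises F8 to 11.

**Further compounds**
F1 | step 3 | 1-(benzotriazol-1-yl)docosan-1-one | CCCCCCCCCCCCCCCCCCCCCC(=O)n1nnc2ccccc12
F2 | step 3 | lithium cyclohex-1-en-1-olate | [Li+].[O-]C1=CCCCC1
F3 | step 4 | docosanal | CCCCCCCCCCCCCCCCCCCCCC=O
F4 | step 4 | 2-docosylidenecyclohexane-1,3-dione | CCCCCCCCCCCCCCCCCCCCCC=C1C(=O)CCCC1=O
F5 | step 4 | 2-docosylcyclohexane-1,3-dione | CCCCCCCCCCCCCCCCCCCCCCC1C(=O)CCCC1=O
F6 | step 4 | 5-oxooctacosanoic acid | CCCCCCCCCCCCCCCCCCCCCCCC(=O)CCCC(=O)O
F7 | step 4 | 5-hydrazinylideneoctacosanoic acid | CCCCCCCCCCCCCCCCCCCCCCCC(=NN)CCCC(=O)O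
F8 | step 5 | 6-(2-henicosyl-1,3-dithiolan-2-yl)hexanoic acid | CCCCCCCCCCCCCCCCCCCCCC1(CCCCCC(=O)O)SCCS1
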